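## Structural features

Ring A is numbered C1–C6 and ring B C1'–C6'. The target 17 is an achiral diaryl ether of two tetrasubstituted benzene rings with no ring fusion. Ring A is a methyl benzoate whose ester-bearing C1 lies between a prenyloxy group at C2 and the bridging ether oxygen at C6, with a methyl group at C4. Ring B is bonded to that oxygen through C1', which lies between C2' (hydroxymethyl) and C6' (prenyloxy), and it carries a methoxy group at C4'. There is no stereocentre and no alkene geometry to control, so the only stereochemical element in the plan is a transient one. The fragile groups are the two aryl prenyl ethers (sensitive to acid, to heat through Claisen shift, and to electrophiles), the benzylic alcohol on an electron-rich ring, and the ester flanked by two ortho substituents. The real difficulty is the C6–O–C1' bond: C1' has two ortho substituents, both rings are electron-rich, and five oxygen functions must be told apart, so direct O-arylation of a phenol is unattractive. The feature exploited is that C1' carries the ether oxygen and is flanked by C2' and C6'. It can therefore be the doubly nucleophilic C2 methylene of a benzofuran-3(2H)-one in which the ring oxygen is already bonded to C6 and the ketone carbon is already bonded to C1. Ring B is then built around C1' by two conjugate additions, and the ketone is later turned into the ring A ester.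

## Logic of the disconnections

17 to 16: the two O–CH2 bonds of the prenyl ethers (at O2 of ring A and O6' of ring B) are cut. These are the acid- and heat-sensitive groups, so they are attached last. Ten carbons are removed and a bisphenol with a free benzylic alcohol is revealed. The forward step must alkylate the two phenols only, on oxygen, and leave the primary alcohol alone.

16 to 15: three acid-labile groups are put back, an acetal on O2 of ring A, a tert-butyl group on O6' and a silyl group on the benzylic oxygen. No skeletal bond is cut. The gain is that O4' (methyl ether) and O6' (tert-butyl ether) are distinguished and that one operation frees all three hydroxyls. The forward step must cleave all three without ionising the benzylic position.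

15 to 13: the O–CH3 bond at C4' and the acyl C–OCH3 bond of the ester are cut, and the ester carbonyl carbon is joined to C1'. This converts the hindered diaryl ether into a spiro ketone in which the C6–O–C1' linkage is simply the ring O–C bond of a benzofuranone. The hard ether bond therefore no longer has to be made by arylation. The forward step needs an alkoxide that attacks the ketone and not the alkoxy-substituted dienone carbon; aromatisation of ring B supplies the driving force.

13 to 6 and 11: the C1'–C2' and C1'–C6' bonds are cut. Both end on the former acidic methylene carbon of 6, and their other ends are the two β-carbons of the cross-conjugated diynone 11. The oxygen pattern of ring B is encoded in 11: the carbonyl becomes O4', the ynol ether oxygen O6', and the silyloxymethyl group sits on the future C2'. The forward step must deliver two conjugate additions from one carbon, the second closing a six-membered ring on an alkyne.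

6 to 5, then to 2 and 3, then to 1: the carboxyl group is restored at C2 of the furanone, the C2–C3 bond is cut as a Claisen-type bond, the aryl O–CH2 bond is cut, and the acetal is removed from one phenol. This leads back to a symmetrical dihydroxybenzoate in which the ester carbon already sits between the two oxygens, so no regiochemical problem arises on ring A. The forward sequence needs a single protection of one of two equivalent phenols and a decarboxylation that spares the acetal.

11 to 10, then to 8 and 9, and 8 to 7: the ketone is taken back to the carbinol, the bond between the carbinol carbon and the alkoxyalkyne is cut, and the formyl carbon is removed from the propargyl ether. All three pieces are simple alkynes. The forward steps must keep the alkoxyalkyne away from acid and heat.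

## Other disconnections considered

Alternative 1: The cut removes, in one operation, the C6–O ether bond and the C1–carboxyl bond of ring A. In the forward direction the ortho-silylaryl triflate A1 would release its aryne under fluoride, in the presence of the phenoxide of the ring B phenol A2 and under carbon dioxide A3. The phenoxide should add at the aryne carbon remote from the prenyloxy group, and the aryl anion formed next to that group should capture A3 to give the acid A4. Esterification and desilylation would complete 17.
- In its favour: it is the most convergent plan, the alkoxy group directs both new bonds to the right carbons, aryne capture tolerates hindered phenoxides, and both prenyl ethers are in place from the start. On convergence and on the number of steps after the coupling it is better than the chosen plan.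
- Against it: arynes react readily with alkenes that carry allylic hydrogens, and both prenyl groups, one of them on the aryne itself, are such alkenes. The phenoxide also equilibrates with A3 to a less nucleophilic carbonate, and the aryl anion can be protonated before it is carboxylated.
- Comparison: three-component capture of this kind is better founded for nitrogen than for oxygen nucleophiles. A2 also needs its own synthesis with three differentiated oxygens on one ring, a problem the chosen plan avoids by building ring B from an acyclic diynone. On handling the hindered ether itself the two plans are equal.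

Alternative 2: The cut opens ring B at C5'–C6' and C3'–C4'. In the forward direction the 4-aryloxycyclobutenone A5 would be heated with methoxyethyne A6. Electrocyclic opening to a vinylketene, regioselective cycloaddition with the ynol ether, a second four-electron opening and six-electron closure (which restores C1'–C6'), and tautomerisation would give the phenol A7. One O-prenylation and desilylation would follow.
- In its favour: ring B is made new with its substitution pattern fixed by mechanism, the C6' hydroxyl appears free and alone, and the ring A prenyl ether is already present. The endgame needs no global acid treatment and no fragmentation, and is one step shorter than in the chosen plan; on these points it is better.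
- Against it: A5, a cyclobutenone with an aryloxy group on its saturated carbon, has no reliable preparation, and this benzannulation is established for carbon-substituted cyclobutenones, not for this type. The ketene intermediates are generated hot beside a prenyl alkene that can intercept them, and A6 is a volatile, hazardous reagent.
- Comparison: the mechanism is as elegant as the chosen one, but the precursor is far harder to reach than 6 and 11, so overall step economy is likely worse.

Alternative 3: The cut opens ring A at C1–C6 and C4–C5. In the forward direction the pyranone A8 would add through its C3 and C6 across the aryl ethynyl ether A9. The bridged lactone would then lose carbon dioxide (A3 again) to give the silyl ether A10, one desilylation away from 17.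
- In its favour: every oxygen is already differentiated and both prenyl ethers are in place. The polarity is matched, since the nucleophilic terminal alkyne carbon meets C6 of the ester-activated pyranone, so the aryloxy group ends up ortho to the ester. The endgame is a single step. On directness after the key step it is better than the chosen plan.
- Against it: A8 carries a donor alkoxy group at C4 and a methyl group at C6, and both make it a sluggish diene. The temperatures then needed are those at which aryl prenyl ethers undergo Claisen rearrangement and 1-alkynyl ethers decompose. A9 must be made from a hindered phenol that needs the same pre-differentiated ring B as A2.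
- Comparison: the chosen plan runs all its bond-forming steps at or below room temperature on robust protecting groups, at the cost of a protecting-group endgame. The alternative is shorter on paper but depends on a thermal step that the target's own functional groups are unlikely to tolerate.

Key step: step 7

Assumption: 7 and 9 are bought as such; 9 and every compound that still carries the tert-butoxyalkyne (10, 11) lose 2-methylpropene on warming and rearrange with acid, so they are kept cold, acid-free and used promptly.

## Route

Step 1
Reactants: 1 methyl 2,6-dihydroxy-4-methylbenzoate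
Product: 2 methyl 2-hydroxy-6-(methoxymethoxy)-4-methylbenzoate
Conditions: MOMCl (1.05 equiv), i-Pr2NEt, CH2Cl2, 0 °C to rt
Reagents that add atoms: chloromethyl methyl ether (MOMCl), COCCl
Why: O-alkylation of a phenol with an α-chloro ether. With one equivalent the reaction should stop at the monoether, because the remaining phenol is then held in a strong hydrogen bond to the ester carbonyl and is less nucleophilic.

Step 2
Reactants: 2 methyl 2-hydroxy-6-(methoxymethoxy)-4-methylbenzoate; 3 methyl bromoacetate
Product: 5 methyl 3-hydroxy-4-(methoxymethoxy)-6-methyl-1-benzofuran-2-carboxylate, via aryloxyacetate diester 4 (not isolated)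
Conditions: K2CO3, DMF, 50 °C; then KOtBu (2.5 equiv), THF, 0 °C to rt; cold dilute HCl to pH 5
Reagents that add atoms: none
Why: Williamson O-alkylation of the remaining phenol, then Dieckmann condensation in the same flask: the aryloxyacetate carbanion attacks the ortho benzoate ester (5-exo-trig) and the product is held as its stabilised enolate. The benzoate has no α-hydrogen, so only one mode of closure exists.

Step 3
Reactants: 5 methyl 3-hydroxy-4-(methoxymethoxy)-6-methyl-1-benzofuran-2-carboxylate
Product: 6 4-(methoxymethoxy)-6-methyl-1-benzofuran-3(2H)-one
Conditions: LiCl, H2O (2 equiv), DMSO, 130 °C, N2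
Reagents that add atoms: none
Why: Krapcho dealkoxycarbonylation: chloride demethylates the β-keto ester by SN2 and the carboxylate loses CO2 through the keto tautomer. The medium stays near neutral, so the acetal is spared the acid that hydrolysis–decarboxylation would need.

Step 4
Reactants: 7 tert-butyl(dimethyl)(prop-2-yn-1-yloxy)silane
Product: 8 4-{[tert-butyl(dimethyl)silyl]oxy}but-2-ynal
Conditions: n-BuLi, THF, −78 °C; DMF, −78 to 0 °C; inverse quench into cold aq KH2PO4
Reagents that add atoms: N,N-dimethylformamide, CN(C)C=O
Why: Formylation of a lithium acetylide with DMF. The hemiaminal alkoxide persists until work-up, and the buffered inverse quench releases the ynal without letting dimethylamine add to it.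

Step 5
Reactants: 9 tert-butoxyethyne; 8 4-{[tert-butyl(dimethyl)silyl]oxy}but-2-ynal
Product: 10 rac-1-tert-butoxy-6-{[tert-butyl(dimethyl)silyl]oxy}hexa-1,4-diyn-3-ol
Conditions: 9, n-BuLi, THF, −78 °C; then 8, −78 °C; H2O quench, cold work-up
Reagents that add atoms: none
Why: 1,2-Addition of a lithium alkoxyacetylide to an aldehyde that has no α-hydrogen. The new carbinol centre forms racemic and is removed by oxidation in step 6.

Step 6
Reactants: 10 rac-1-tert-butoxy-6-{[tert-butyl(dimethyl)silyl]oxy}hexa-1,4-diyn-3-ol
Product: 11 1-tert-butoxy-6-{[tert-butyl(dimethyl)silyl]oxy}hexa-1,4-diyn-3-one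
Conditions: activated MnO2 (excess), CH2Cl2, 0 °C to rt; filtration, used directly
Reagents that add atoms: none
Why: Oxidation of a doubly propargylic alcohol with MnO2, neutral and heterogeneous, so the alkoxyalkyne and the silyl ether see neither acid nor base.

Step 7
Reactants: 6 4-(methoxymethoxy)-6-methyl-1-benzofuran-3(2H)-one; 11 1-tert-butoxy-6-{[tert-butyl(dimethyl)silyl]oxy}hexa-1,4-diyn-3-one
Product: 13 rac-6'-tert-butoxy-2'-({[tert-butyl(dimethyl)silyl]oxy}methyl)-4-(methoxymethoxy)-6-methyl-3H-spiro[1-benzofuran-2,1'-cyclohexa-2',5'-diene]-3,4'-dione, via Z-enynone monoadduct 12 (not isolated)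
Conditions: 6 (1.0 equiv), 11 (1.1 equiv), KOtBu (0.2 equiv, added last), THF/t-BuOH 10:1, 0.02 M, −20 to 0 °C; AcOH quench; chromatography on Et3N-deactivated silica
Reagents that add atoms: none
Why: Substoichiometric KOtBu converts 6 into its C2 enolate, which adds as a soft carbon nucleophile to a β-alkyne carbon of 11, most likely first at the more electrophilic silyloxymethyl-substituted arm, and protonation of the allenolate gives enynone 12. The C2–H of 12 is still acidic, and in its extended enolate the new C=C bond can equilibrate to the Z geometry from which C2 reaches the second ynone terminus. A second conjugate addition, 6-endo-dig and allowed for an alkyne acceptor, forms the other bond to the same carbon and closes ring B as a cross-conjugated cyclohexa-2,5-dienone spiro-fused at C1'. The closest known reaction type is the base-mediated double Michael spiroannulation of benzofuran-3(2H)-ones with cross-conjugated alkynyl ketones; here both acceptor arms are alkynes, so the new ring arrives at the dienone oxidation level. The spiro carbon is the only new stereocentre; nothing controls it, 13 is racemic, and this does not matter because the centre becomes an aromatic carbon in step 8. The step needs C- over O-addition of the ambident enolate (favoured by the soft acceptor and by reversibility of an O-adduct), ring closure over capture of 12 by a second enolate (favoured by dilution and a slight excess of 11), and survival of the acceptor (the base is present almost only as the weakly basic enolate, which holds back alkoxide addition and propargyl–allenyl isomerisation). Because both additions end on the same carbon, the order in which the two arms react does not change the product, and the two ring B oxygens emerge differentiated as ketone (C4') and tert-butyl enol ether (C6').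

Step 8
Reactants: 13 rac-6'-tert-butoxy-2'-({[tert-butyl(dimethyl)silyl]oxy}methyl)-4-(methoxymethoxy)-6-methyl-3H-spiro[1-benzofuran-2,1'-cyclohexa-2',5'-diene]-3,4'-dione
Product: 15 methyl 2-[2-tert-butoxy-6-({[tert-butyl(dimethyl)silyl]oxy}methyl)-4-methoxyphenoxy]-6-(methoxymethoxy)-4-methylbenzoate, via sodium phenoxide 14 (not isolated)
Conditions: NaOMe (1.2 equiv), MeOH/THF, 0 °C; then MeI (5 equiv), DMF, rt
Reagents that add atoms: sodium methoxide, C[O-].[Na+]; iodomethane, CI
Why: Retro-Claisen (Haller–Bauer-type) cleavage of a non-enolisable ketone: methoxide adds to the α-oxygenated aryl ketone and the tetrahedral intermediate expels C1' as part of an aromatic phenoxide, which drives the reaction and erases the spiro stereocentre. The phenoxide 14 is the only acidic site and is O-methylated in the same flask (Williamson). The bulky tert-butoxy group and the adjacent quaternary carbon should slow competing addition–elimination at C6'.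

Step 9
Reactants: 15 methyl 2-[2-tert-butoxy-6-({[tert-butyl(dimethyl)silyl]oxy}methyl)-4-methoxyphenoxy]-6-(methoxymethoxy)-4-methylbenzoate
Product: 16 methyl 2-hydroxy-6-[2-hydroxy-6-(hydroxymethyl)-4-methoxyphenoxy]-4-methylbenzoate
Conditions: HCl (about 3 M in MeOH), 0 to 40 °C
Reagents that add atoms: none
Why: Acetal solvolysis, silyl ether methanolysis and SN1/E1 cleavage of the aryl tert-butyl ether are all acid-catalysed; methanol traps formaldehyde as its dimethyl acetal and keeps tert-butyl cations from alkylating ring B. The benzylic cation is poorly stabilised (only the ortho aryloxy group is conjugated, the other two oxygens are meta), so the alcohol should survive, and the methyl ester is safe because exchange with methanol is degenerate.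

Step 10
Reactants: 16 methyl 2-hydroxy-6-[2-hydroxy-6-(hydroxymethyl)-4-methoxyphenoxy]-4-methylbenzoate
Product: 17 methyl 2-{2-(hydroxymethyl)-4-methoxy-6-[(3-methylbut-2-en-1-yl)oxy]phenoxy}-4-methyl-6-[(3-methylbut-2-en-1-yl)oxy]benzoate
Conditions: prenyl bromide (2.4 equiv), K2CO3, DMF, rt to 40 °C
Reagents that add atoms: 1-bromo-3-methylbut-2-ene (prenyl bromide), CC(C)=CCBr
Why: Williamson ether synthesis: carbonate deprotonates only the two phenols and not the benzylic alcohol, and the polar aprotic medium favours O- over C-alkylation. SN2 at the primary allylic bromide keeps the prenyl group unrearranged.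

## Compound list

1 | methyl 2,6-dihydroxy-4-methylbenzoate | COC(=O)c1c(O)cc(C)cc1O | starting material
2 | methyl 2-hydroxy-6-(methoxymethoxy)-4-methylbenzoate | COCOc1cc(C)cc(O)c1C(=O)OC | intermediate
3 | methyl bromoacetate | COC(=O)CBr | starting material
4 | methyl 2-(2-methoxy-2-oxoethoxy)-6-(methoxymethoxy)-4-methylbenzoate | COCOc1cc(C)cc(OCC(=O)OC)c1C(=O)OC | intermediate (not isolated)
5 | methyl 3-hydroxy-4-(methoxymethoxy)-6-methyl-1-benzofuran-2-carboxylate | COCOc1cc(C)cc2oc(C(=O)OC)c(O)c12 | intermediate
6 | 4-(methoxymethoxy)-6-methyl-1-benzofuran-3(2H)-one | COCOc1cc(C)cc2OCC(=O)c12 | intermediate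
7 | tert-butyl(dimethyl)(prop-2-yn-1-yloxy)silane | C#CCO[Si](C)(C)C(C)(C)C | starting material
8 | 4-{[tert-butyl(dimethyl)silyl]oxy}but-2-ynal | O=CC#CCO[Si](C)(C)C(C)(C)C | intermediate
9 | tert-butoxyethyne | CC(C)(C)OC#C | starting material
10 | rac-1-tert-butoxy-6-{[tert-butyl(dimethyl)silyl]oxy}hexa-1,4-diyn-3-ol | CC(C)(C)OC#CC(O)C#CCO[Si](C)(C)C(C)(C)C | intermediate
11 | 1-tert-butoxy-6-{[tert-butyl(dimethyl)silyl]oxy}hexa-1,4-diyn-3-one | CC(C)(C)OC#CC(=O)C#CCO[Si](C)(C)C(C)(C)C | intermediate
12 | rac-2-[(2Z)-6-tert-butoxy-1-{[tert-butyl(dimethyl)silyl]oxy}-4-oxohex-2-en-5-yn-2-yl]-4-(methoxymethoxy)-6-methyl-1-benzofuran-3(2H)-one | COCOc1cc(C)cc2OC(C(=O)c12)/C(CO[Si](C)(C)C(C)(C)C)=C\C(=O)C#COC(C)(C)C | intermediate (not isolated)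
13 | rac-6'-tert-butoxy-2'-({[tert-butyl(dimethyl)silyl]oxy}methyl)-4-(methoxymethoxy)-6-methyl-3H-spiro[1-benzofuran-2,1'-cyclohexa-2',5'-diene]-3,4'-dione | COCOc1cc(C)cc2OC3(C(=O)c12)C(CO[Si](C)(C)C(C)(C)C)=CC(=O)C=C3OC(C)(C)C | intermediate
14 | sodium 3-tert-butoxy-5-({[tert-butyl(dimethyl)silyl]oxy}methyl)-4-[2-(methoxycarbonyl)-3-(methoxymethoxy)-5-methylphenoxy]phenolate | COCOc1cc(C)cc(Oc2c(CO[Si](C)(C)C(C)(C)C)cc([O-])cc2OC(C)(C)C)c1C(=O)OC.[Na+] | intermediate (not isolated)
15 | methyl 2-[2-tert-butoxy-6-({[tert-butyl(dimethyl)silyl]oxy}methyl)-4-methoxyphenoxy]-6-(methoxymethoxy)-4-methylbenzoate | COCOc1cc(C)cc(Oc2c(CO[Si](C)(C)C(C)(C)C)cc(OC)cc2OC(C)(C)C)c1C(=O)OC | intermediate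
16 | methyl 2-hydroxy-6-[2-hydroxy-6-(hydroxymethyl)-4-methoxyphenoxy]-4-methylbenzoate | COC(=O)c1c(O)cc(C)cc1Oc1c(CO)cc(OC)cc1O | intermediate
17 | methyl 2-{2-(hydroxymethyl)-4-methoxy-6-[(3-methylbut-2-en-1-yl)oxy]phenoxy}-4-methyl-6-[(3-methylbut-2-en-1-yl)oxy]benzoate | COC(=O)c1c(OCC=C(C)C)cc(C)cc1Oc1c(CO)cc(OC)cc1OCC=C(C)C | target

## Step count and least certain steps

Total step count: 10. Longest linear sequence: 7 steps (1, 2, 3, 7, 8, 9, 10; the branch 4, 5, 6, which joins at step 7, is equally long).

Step 7 (key step). What may go wrong: capture of monoadduct 12 by a second enolate before ring closure, base-induced destruction of 11 (alkoxide addition to an ynone arm, propargyl-to-allenyl isomerisation next to the silyl ether), and O- instead of C-addition. The cause is that a diynone is a more aggressive and more base-sensitive acceptor than the enyne ketones for which this annulation is best established. Fallback: go back to that acceptor type and introduce the second ring double bond afterwards. The fallback sets out from 6 and 9. Lithiated 9 is added to (E)-4-{[tert-butyl(dimethyl)silyl]oxy}but-2-enal F1 to give rac-(E)-1-tert-butoxy-6-{[tert-butyl(dimethyl)silyl]oxy}hex-4-en-1-yn-3-ol F2, and MnO2 oxidation gives (E)-1-tert-butoxy-6-{[tert-butyl(dimethyl)silyl]oxy}hex-4-en-1-yn-3-one F3. KOtBu-catalysed double Michael addition of 6 to F3 (second closure 6-endo-trig) should give the spiro cyclohexenone 2'-tert-butoxy-6'-({[tert-butyl(dimethyl)silyl]oxy}methyl)-4-(methoxymethoxy)-6-methyl-3H-spiro[1-benzofuran-2,1'-cyclohex-2'-ene]-3,4'-dione F4, racemic and as a mixture of two diastereomers, both usable. Kinetic enolisation at its only α-methylene (LiN(i-Pr)2 with TMSCl present, THF, −78 °C) gives the trimethylsilyl dienol ether of the spiro cyclohexenone F5. Saegusa–Ito dehydrosilylation with Pd(OAc)2 in MeCN then brings the sequence back to the route at 13.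

Step 6. What may go wrong: loss of the alkoxyalkyne during oxidation and handling, by Meyer–Schuster-type rearrangement of 10 on acidic surfaces, thermal loss of 2-methylpropene, or hydration of the push-pull ynone, because 10 and 11 are both latent ester or ketene equivalents. Fallback: avoid the alcohol oxidation level altogether. The fallback sets out from 7 (and 9). Lithiation of 7 and acylation with N-methoxy-N-methylcarbamoyl chloride give 4-{[tert-butyl(dimethyl)silyl]oxy}-N-methoxy-N-methylbut-2-ynamide F6. Addition of lithiated 9 at −78 °C, followed by a cold buffered inverse quench that keeps the liberated hydroxylamine protonated, should release the ketone directly and return to the route at 11.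

Step 8. What may go wrong: addition–elimination of methoxide at C6', which would exchange the tert-butoxy group for methoxy and erase the distinction between O4' and O6', and sluggish methylation of the phenoxide in a protic medium. Fallback: take methoxide out of the ring opening. The fallback sets out from 13. Cleavage with hydroxide generated from KOtBu and water (2:1) in THF, where alkoxide exchange at C6' is degenerate, should give 2-[2-tert-butoxy-6-({[tert-butyl(dimethyl)silyl]oxy}methyl)-4-hydroxyphenoxy]-6-(methoxymethoxy)-4-methylbenzoic acid F7. Exhaustive methylation of its carboxylate and phenoxide with MeI and K2CO3 in DMF installs the ester and the aryl methyl ether together and returns to the route at 15.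

Step 9. What may go wrong: ionisation of the benzylic alcohol (solvolysis to a methyl ether or chloride, or alkylation of another ring), C-alkylation of ring B by tert-butyl cations, or incomplete cleavage of the aryl tert-butyl ether under conditions mild enough for the rest. Fallback: mask the benzylic oxygen as an ester before any strong acid is used. The fallback sets out from 15.
- Bu4NF in THF gives methyl 2-[2-tert-butoxy-6-(hydroxymethyl)-4-methoxyphenoxy]-6-(methoxymethoxy)-4-methylbenzoate F8.
- Ac2O and pyridine give methyl 2-[2-(acetoxymethyl)-6-tert-butoxy-4-methoxyphenoxy]-6-(methoxymethoxy)-4-methylbenzoate F9.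
- TFA in wet CH2Cl2 with anisole as cation trap removes the acetal and the tert-butyl group to give methyl 2-[2-(acetoxymethyl)-6-hydroxy-4-methoxyphenoxy]-6-hydroxy-4-methylbenzoate F10.
- Prenyl bromide and K2CO3 in DMF give methyl 2-{2-(acetoxymethyl)-4-methoxy-6-[(3-methylbut-2-en-1-yl)oxy]phenoxy}-4-methyl-6-[(3-methylbut-2-en-1-yl)oxy]benzoate F11.
- K2CO3 in MeOH removes the acetate, with degenerate exchange at the methyl ester, and the sequence comes back to the route at 17.

Step 3. What may go wrong: slow demethylation of the strongly enolised ester, and self-condensation or air oxidation of the base-sensitive product at the temperature needed. Fallback: accept loss of the acetal and put it back. The fallback sets out from 5. Hydrolysis and decarboxylation in refluxing aqueous HCl/AcOH should give 4-hydroxy-6-methyl-1-benzofuran-3(2H)-one F12. Its phenol is re-protected with MOMCl and i-Pr2NEt in CH2Cl2, and the sequence returns to the route at 6.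

## Further compounds

F1 | step 7 | (E)-4-{[tert-butyl(dimethyl)silyl]oxy}but-2-enal | CC(C)(C)[Si](C)(C)OC/C=C/C=O
F2 | step 7 | rac-(E)-1-tert-butoxy-6-{[tert-butyl(dimethyl)silyl]oxy}hex-4-en-1-yn-3-ol | CC(C)(C)OC#CC(O)/C=C/CO[Si](C)(C)C(C)(C)C
F3 | step 7 | (E)-1-tert-butoxy-6-{[tert-butyl(dimethyl)silyl]oxy}hex-4-en-1-yn-3-one | CC(C)(C)OC#CC(=O)/C=C/CO[Si](C)(C)C(C)(C)C
F4 | step 7 | 2'-tert-butoxy-6'-({[tert-butyl(dimethyl)silyl]oxy}methyl)-4-(methoxymethoxy)-6-methyl-3H-spiro[1-benzofuran-2,1'-cyclohex-2'-ene]-3,4'-dione (racemic, both diastereomers) | COCOc1cc(C)cc2OC3(C(=O)c12)C(CO[Si](C)(C)C(C)(C)C)CC(=O)C=C3OC(C)(C)C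
F5 | step 7 | trimethylsilyl dienol ether of the spiro cyclohexenone (racemic, both diastereomers) | COCOc1cc(C)cc2OC3(C(=O)c12)C(CO[Si](C)(C)C(C)(C)C)C=C(O[Si](C)(C)C)C=C3OC(C)(C)C
F6 | step 6 | 4-{[tert-butyl(dimethyl)silyl]oxy}-N-methoxy-N-methylbut-2-ynamide | CON(C)C(=O)C#CCO[Si](C)(C)C(C)(C)C
F7 | step 8 | 2-[2-tert-butoxy-6-({[tert-butyl(dimethyl)silyl]oxy}methyl)-4-hydroxyphenoxy]-6-(methoxymethoxy)-4-methylbenzoic acid | COCOc1cc(C)cc(Oc2c(CO[Si](C)(C)C(C)(C)C)cc(O)cc2OC(C)(C)C)c1C(=O)O
F8 | step 9 | methyl 2-[2-tert-butoxy-6-(hydroxymethyl)-4-methoxyphenoxy]-6-(methoxymethoxy)-4-methylbenzoate | COCOc1cc(C)cc(Oc2c(CO)cc(OC)cc2OC(C)(C)C)c1C(=O)OC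
F9 | step 9 | methyl 2-[2-(acetoxymethyl)-6-tert-butoxy-4-methoxyphenoxy]-6-(methoxymethoxy)-4-methylbenzoate | COCOc1cc(C)cc(Oc2c(COC(C)=O)cc(OC)cc2OC(C)(C)C)c1C(=O)OC
F10 | step 9 | methyl 2-[2-(acetoxymethyl)-6-hydroxy-4-methoxyphenoxy]-6-hydroxy-4-methylbenzoate | COC(=O)c1c(O)cc(C)cc1Oc1c(COC(C)=O)cc(OC)cc1O
F11 | step 9 | methyl 2-{2-(acetoxymethyl)-4-methoxy-6-[(3-methylbut-2-en-1-yl)oxy]phenoxy}-4-methyl-6-[(3-methylbut-2-en-1-yl)oxy]benzoate | COC(=O)c1c(OCC=C(C)C)cc(C)cc1Oc1c(COC(C)=O)cc(OC)cc1OCC=C(C)C
F12 | step 3 | 4-hydroxy-6-methyl-1-benzofuran-3(2H)-one | Cc1cc(O)c2C(=O)COc2c1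
A1 | alternative 1 | 5-methyl-3-[(3-methylbut-2-en-1-yl)oxy]-2-(trimethylsilyl)phenyl trifluoromethanesulfonate | Cc1cc(OCC=C(C)C)c([Si](C)(C)C)c(OS(=O)(=O)C(F)(F)F)c1
A2 | alternative 1 | 4-methoxy-2-[(3-methylbut-2-en-1-yl)oxy]-6-({[tri(propan-2-yl)silyl]oxy}methyl)phenol | Oc1c(CO[Si](C(C)C)(C(C)C)C(C)C)cc(OC)cc1OCC=C(C)C
A3 | alternative 1 | carbon dioxide | O=C=O
A4 | alternative 1 | 2-{4-methoxy-2-[(3-methylbut-2-en-1-yl)oxy]-6-({[tri(propan-2-yl)silyl]oxy}methyl)phenoxy}-4-methyl-6-[(3-methylbut-2-en-1-yl)oxy]benzoic acid | OC(=O)c1c(OCC=C(C)C)cc(C)cc1Oc1c(CO[Si](C(C)C)(C(C)C)C(C)C)cc(OC)cc1OCC=C(C)C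
A5 | alternative 2 | rac-methyl 2-{[2-({[tert-butyl(dimethyl)silyl]oxy}methyl)-4-oxocyclobut-2-en-1-yl]oxy}-4-methyl-6-[(3-methylbut-2-en-1-yl)oxy]benzoate | COC(=O)c1c(OCC=C(C)C)cc(C)cc1OC1C(=O)C=C1CO[Si](C)(C)C(C)(C)C
A6 | alternative 2 | methoxyethyne | COC#C
A7 | alternative 2 | methyl 2-[2-({[tert-butyl(dimethyl)silyl]oxy}methyl)-6-hydroxy-4-methoxyphenoxy]-4-methyl-6-[(3-methylbut-2-en-1-yl)oxy]benzoate | COC(=O)c1c(OCC=C(C)C)cc(C)cc1Oc1c(O)cc(OC)cc1CO[Si](C)(C)C(C)(C)C
A8 | alternative 3 | methyl 6-methyl-4-[(3-methylbut-2-en-1-yl)oxy]-2-oxo-2H-pyran-3-carboxylate | COC(=O)C1=C(OCC=C(C)C)C=C(C)OC1=O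
A9 | alternative 3 | tert-butyl({2-(ethynyloxy)-5-methoxy-3-[(3-methylbut-2-en-1-yl)oxy]phenyl}methoxy)dimethylsilane | C#COc1c(CO[Si](C)(C)C(C)(C)C)cc(OC)cc1OCC=C(C)C
A10 | alternative 3 | methyl 2-{2-({[tert-butyl(dimethyl)silyl]oxy}methyl)-4-methoxy-6-[(3-methylbut-2-en-1-yl)oxy]phenoxy}-4-methyl-6-[(3-methylbut-2-en-1-yl)oxy]benzoate | COC(=O)c1c(OCC=C(C)C)cc(C)cc1Oc1c(CO[Si](C)(C)C(C)(C)C)cc(OC)cc1OCC=C(C)C
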